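3 questions stand on this flask, and you can meet them with one concentration, that of free G.

    D + G ⇌ D.G, settled at all times (K1 = 4.4 /M)
    D.G → Q (k2 = 0.0030 /s)
    J ⇌ Q, rate k3*(cs3 - [Q]) while solid is left; crystals form when [Q] > cs3 (cs3 = 9.2 mM, k3 = 0.47 /s)

D 0.18 M; G 2.00 equiv; time 5.0 min

- what is said of Q includes J
- J is a solid; its amount is given per volume of the solution
- run time (flask): 5.0 min

- alpha: doubling the dissolution coefficient of step 3, all else as stated
- eta: doubling the solubility in step 3, all else as stated
- delta: doubling the amount of G, all else as stated

1. how much Q and J together there is at 5.0 min, in percent of the D charged
2. the change that raises the amount of Q and J together at 5.0 min, in percent of the D charged most ("none" if none brings more than 2 percentage points) (alpha / eta / delta / none)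
3. amount of Q and J together at 5.0 min, in percent of the D charged, after eta

Step 3 moves material between dissolved Q and J, so their sum grows by step 2, at k2 times the concentration of D.G. Step 1 stays at balance, so the part of the unconverted D sitting as D.G is x/(1+x), where x is the equilibrium constant of step 1 times free G. Well below one, x makes the rate first order in G; well above one, the rate stops feeling G. With G at its charge, x is 1.6, which lies between those ends and gives 61.3% for the bound share, the part of the unconverted D held as D.G.

The bench rule is to call G an excess, hold it constant and treat D as pseudo-first-order, with rate constant k2 times that share. Over 5.0 min this gives 42.4%. The border of the rule lies in the ratio of charges: at 2.00 equiv, full conversion of D would take half of the G, so holding G at its charge is not an honest step in this flask. With G at half its charge throughout, the rule gives 32.8%, so I put the answer between these two figures. Doubling G under the held rule gives 49.5%, a gain of 7.1 percentage points, so I choose delta. Since eta acts on step 3, I expect it to leave the sum unchanged.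

The forecast gives 37.5%, names delta and puts the amount after eta at 37.5%, holding that “Step 3 only moves material between dissolved Q and crystals J”.

The simulated flask gives 37.5%. The best change is delta, worth 10 points, and after eta the amount is 37.5%.

This flask reads 37.5% mainly because it is read at 5.00 min and not ten times later: at 50.0 min the same run reads 98.5%. At 5.00 min, free G in this flask stands at 65.4% of its charge, which puts the bound share at 51.1%, against 61.3% with G at its charge. In the neighbour flask with 3.40 equiv of G, free G ends at 76% of that larger charge, the bound share comes to 67.4%, and Q and J together reach 45.6%.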